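**Plan**
- The retrosynthesis first returns both phenols to methyl ethers and the bridging CH2 to a C=O, then cuts both aryl–carbon bonds of that carbon in one operation: C(bridge)–C4 of ring A (3-bromo-4-oxygenated phenyl) and C(bridge)–C4' of ring B (3,5-dibromo-4-oxygenated phenyl).
- Enabling feature: the single bridging carbon is bonded only to two different aryl carbons, each para to its ring oxygen and meta to every bromine. It therefore maps onto a one-carbon dielectrophile (a urea C=O) flanked by two aryl nucleophiles that already carry their bromines.
- Forward: the ring A iodide comes from para-iodination of 2-bromoanisole, and the ring B iodide from para-iodination then O-methylation of 2,6-dibromophenol. Both are converted to arylmagnesium reagents and added in sequence (ring A, then ring B) to N,N'-dimethoxy-N,N'-dimethylurea to give the unsymmetrical benzophenone.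
- The ketone is then deoxygenated to CH2 and both methyl ethers are cleaved. No ring is formed; both benzene rings are bought.
- Stereochemistry (remark on the chemistry): the target has no stereocentre or other stereogenic element, so "single enantiomer" imposes no requirement and nothing has to be set or preserved.

Key step: step 4

**Route**

Step 1
Reactants: 1 2-bromoanisole
Product: 2 2-bromo-4-iodoanisole
Conditions: NIS (1.1 equiv), TFA, MeCN, rt
Reagents that add atoms: N-iodosuccinimide, O=C1CCC(=O)N1I
Why: Electrophilic aromatic iodination (SEAr) with acid-activated NIS should go para to the methoxy group, the strongest director, at C4, which is less hindered than C6, and should stop at the mono-iodide because the product is deactivated.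

Step 2
Reactants: 3 2,6-dibromophenol
Product: 4 2,6-dibromo-4-iodophenol
Conditions: NIS (1.05 equiv), p-TsOH·H2O (10 mol %), MeCN, 0 °C → rt
Reagents that add atoms: N-iodosuccinimide, O=C1CCC(=O)N1I
Why: SEAr iodination of a phenol with NIS under Brønsted acid catalysis can only take the para carbon, because both ortho positions carry bromine and the meta positions are not activated.

Step 3
Reactants: 4 2,6-dibromo-4-iodophenol
Product: 5 2,6-dibromo-4-iodoanisole
Conditions: MeI (1.5 equiv), K2CO3, DMF, rt
Reagents that add atoms: iodomethane, CI
Why: Williamson ether synthesis, in which the acidic 2,6-dibromophenol is deprotonated by carbonate and the phenoxide is methylated by SN2 on iodomethane while the aryl halides stay inert.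

Step 4
Reactants: 2 2-bromo-4-iodoanisole; 5 2,6-dibromo-4-iodoanisole; 6 N,N'-dimethoxy-N,N'-dimethylurea
Product: 12 (3-bromo-4-methoxyphenyl)(3,5-dibromo-4-methoxyphenyl)methanone, via ring-A arylmagnesium chloride 7 (not isolated), via ring-A bis(amino) magnesium alkoxide 8 (not isolated), via ring-A Weinreb amide 9 (not isolated), via ring-B arylmagnesium chloride 10 (not isolated), via ketone-level magnesium chelate 11 (not isolated)
Conditions: 2, i-PrMgCl·LiCl (0.98 equiv), THF, −20 → 0 °C; slow cannulation into 6 (1.05 equiv), THF, −40 °C, then 0 °C; then 10 [from 5 (1.3 equiv), i-PrMgCl·LiCl (1.25 equiv), THF, −40 → −20 °C], 0 °C → rt; 1 M HCl, 0 °C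
Reagents that add atoms: none
Why: Turbo-Grignard iodine–magnesium exchange turns each aryl iodide into its arylmagnesium chloride at the C–I carbon only, because C–I exchanges far faster than C–Br at −40 to 0 °C, and with magnesium meta to every bromine no aryne can form. Grignard 7 adds to the urea carbonyl to give the tetrahedral alkoxide 8, which on warming expels MeN(OMe)MgCl and leaves Weinreb amide 9; Grignard 10 then adds to 9 to give the five-membered N-methoxy magnesium chelate 11, which cannot collapse before the acidic quench liberates ketone 12. The closest known reaction type is the Weinreb ketone synthesis, run twice in one pot on a urea that serves as a carbonyl dication equivalent, with two different organometallics added in sequence. No ring closes and no stereocentre is formed, so only chemoselectivity and order of addition matter. One aryl per stage should be secured by using slightly less than one equivalent of exchange reagent (no free i-PrMgCl), by adding 7 slowly to a small excess of urea at −40 °C so that 8 persists until 7 is consumed, and by the stability of chelate 11 towards a third addition. The more nucleophilic mono-bromo Grignard is matched with the less electrophilic urea, and the less nucleophilic dibromo Grignard with the more electrophilic amide.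

Step 5
Reactants: 12 (3-bromo-4-methoxyphenyl)(3,5-dibromo-4-methoxyphenyl)methanone
Product: 14 1,3-dibromo-5-(3-bromo-4-methoxybenzyl)-2-methoxybenzene, via diarylmethanol 13 (not isolated)
Conditions: Et3SiH (3 equiv), TFA, TfOH (10 mol %), CH2Cl2, 0 °C → rt
Reagents that add atoms: none
Why: Ionic hydrogenation (silane/acid deoxygenation of a diaryl ketone), in which the protonated carbonyl accepts hydride from Et3SiH to give carbinol 13, which ionises to a diarylmethyl cation stabilised by the para-methoxy group of ring A and is trapped by a second hydride, while aryl bromides and methyl ethers do not react.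

Step 6
Reactants: 14 1,3-dibromo-5-(3-bromo-4-methoxybenzyl)-2-methoxybenzene
Product: 16 2,6-dibromo-4-(3-bromo-4-hydroxybenzyl)phenol (target), via bis(dibromoboryl) ether 15 (not isolated)
Conditions: BBr3 (4 equiv), CH2Cl2, −78 °C → rt; then H2O, 0 °C
Reagents that add atoms: none
Why: Lewis-acid cleavage of aryl methyl ethers with BBr3, in which boron binds each ether oxygen, bromide removes the methyl group by SN2 to give the aryl dibromoborinate 15, and water then frees both phenols without touching the C–Br bonds or the benzylic CH2.

**Compound list**

1 | 2-bromoanisole (1-bromo-2-methoxybenzene) | COc1ccccc1Br | starting material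
2 | 2-bromo-4-iodoanisole (2-bromo-4-iodo-1-methoxybenzene) | COc1ccc(I)cc1Br | intermediate
3 | 2,6-dibromophenol | Oc1c(Br)cccc1Br | starting material
4 | 2,6-dibromo-4-iodophenol | Oc1c(Br)cc(I)cc1Br | intermediate
5 | 2,6-dibromo-4-iodoanisole (1,3-dibromo-5-iodo-2-methoxybenzene) | COc1c(Br)cc(I)cc1Br | intermediate
6 | N,N'-dimethoxy-N,N'-dimethylurea | CON(C)C(=O)N(C)OC | starting material
7 | (3-bromo-4-methoxyphenyl)magnesium chloride (LiCl complex, formed in situ) | COc1ccc([Mg]Cl)cc1Br | intermediate
8 | chloromagnesium (3-bromo-4-methoxyphenyl)bis[methoxy(methyl)amino]methanolate (formed in situ) | COc1ccc(C(O[Mg]Cl)(N(C)OC)N(C)OC)cc1Br | intermediate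
9 | 3-bromo-N,4-dimethoxy-N-methylbenzamide (formed in situ) | COc1ccc(C(=O)N(C)OC)cc1Br | intermediate
10 | (3,5-dibromo-4-methoxyphenyl)magnesium chloride (LiCl complex, formed in situ) | COc1c(Br)cc([Mg]Cl)cc1Br | intermediate
11 | chloromagnesium (3-bromo-4-methoxyphenyl)(3,5-dibromo-4-methoxyphenyl)[methoxy(methyl)amino]methanolate (racemic, formed in situ) | COc1ccc(C(O[Mg]Cl)(N(C)OC)c2cc(Br)c(OC)c(Br)c2)cc1Br | intermediate
12 | (3-bromo-4-methoxyphenyl)(3,5-dibromo-4-methoxyphenyl)methanone | COc1ccc(C(=O)c2cc(Br)c(OC)c(Br)c2)cc1Br | intermediate
13 | (3-bromo-4-methoxyphenyl)(3,5-dibromo-4-methoxyphenyl)methanol (racemic, formed in situ) | COc1ccc(C(O)c2cc(Br)c(OC)c(Br)c2)cc1Br | intermediate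
14 | 1,3-dibromo-5-(3-bromo-4-methoxybenzyl)-2-methoxybenzene | COc1ccc(Cc2cc(Br)c(OC)c(Br)c2)cc1Br | intermediate
15 | dibromo{2-bromo-4-[3,5-dibromo-4-(dibromoboranyloxy)benzyl]phenoxy}borane (formed in situ) | BrB(Br)Oc1ccc(Cc2cc(Br)c(OB(Br)Br)c(Br)c2)cc1Br | intermediate
16 | 2,6-dibromo-4-(3-bromo-4-hydroxybenzyl)phenol | Oc1ccc(Cc2cc(Br)c(O)c(Br)c2)cc1Br | target

**Step count**

Total steps: 6. Longest linear sequence: 5 steps (3 → 4 → 5 → 12 → 14 → 16); the ring A branch (1 → 2) joins at step 4.

**Steps most likely to fail**

Step 4. The order of the double addition may break down in three ways: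
- the first tetrahedral adduct may collapse while the ring A Grignard is still present, which would give symmetrical ketone;
- the halogen–magnesium exchange may stray to a C–Br bond flanking a methoxy group;
- the electron-poor ring B Grignard may add too slowly to the amide.

The fallback sets out from 1 and returns at 12. Purchased 3,5-dibromo-4-methoxybenzoic acid F1 would be converted with oxalyl chloride and catalytic DMF in CH2Cl2 into 3,5-dibromo-4-methoxybenzoyl chloride F2. This should acylate 2-bromoanisole 1 para to its methoxy group under AlCl3 in CH2Cl2 at 0 °C (Friedel–Crafts acylation) to give ketone 12. The ring B–carbonyl bond is then bought with the acid, and the ring A–carbonyl bond is made by SEAr instead of by an organometallic, so neither exchange selectivity nor order of addition is needed.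

Step 5. Hydride transfer to a bromine-deactivated diarylmethyl cation may be slow, so the reduction may stall at the carbinol stage or the cation may alkylate the electron-rich ring of a second molecule. The fallback sets out from 12 and returns at 14. Condensation with tosylhydrazide (EtOH, cat. HCl, reflux) should give (3-bromo-4-methoxyphenyl)(3,5-dibromo-4-methoxyphenyl)methanone tosylhydrazone F3 (either C=N geometry). This would be reduced with catecholborane in CHCl3 at 0 °C → rt and then decomposed with NaOAc·3H2O at reflux (Caglioti-type reduction). The intermediate diazene loses N2 to give 14 without any benzylic cation.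

Step 6. Cleavage of one ether may be incomplete, or the electron-rich tribromo diarylmethane may undergo acid-driven side reactions (protodebromination, transbenzylation) under BBr3 and the HBr formed on quench. The fallback sets out from 14 and returns at 16. Nucleophilic demethylation with sodium ethanethiolate in DMF at 110 °C, followed by dilute HCl, should remove both methyl groups by SN2 attack of thiolate at the methyl carbons. The ortho-bromines make both phenoxides good leaving groups, and the medium stays basic throughout.

**Further compounds**

F1 | step 4 | 3,5-dibromo-4-methoxybenzoic acid (purchased) | COc1c(Br)cc(C(=O)O)cc1Br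
F2 | step 4 | 3,5-dibromo-4-methoxybenzoyl chloride | COc1c(Br)cc(C(Cl)=O)cc1Br
F3 | step 5 | (3-bromo-4-methoxyphenyl)(3,5-dibromo-4-methoxyphenyl)methanone tosylhydrazone | COc1ccc(C(=NNS(=O)(=O)c2ccc(C)cc2)c2cc(Br)c(OC)c(Br)c2)cc1Br
F0 | step 6 | none | none
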